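The butenolide is disconnected at the bond between the lactone oxygen O1 and the quaternary carbon C5 (furan-2(5H)-one numbering: C2=O, C3–OMe, C4–aryl, C5). Because C3=C4–C5 of the furanone is an allene carbon chain in disguise, the ring is closed by a zerovalent-palladium-catalysed arylative cyclisation of an axially chiral 2-methoxy-2,3-allenoic acid: in one operation the carboxylate oxygen bonds to the allene terminus (C5), the protected catechol ring is delivered to the central carbon (C4), and the allene axis is translated into the quaternary stereocentre. The precursor is an open-chain, tetrasubstituted allene-1,3-dicarboxylic acid monoester whose axis is set by asymmetric phase-transfer benzylation with the enantiopure chromanylmethyl bromide.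

Key step: step 13

Assumption (step 10): the route is written for the ammonium catalyst enantiomer that gives 17.
Assumption (step 13): oxygen and palladium are taken to add anti across the distal allene double bond, which maps the (Sa) axis onto (5S).
Assumption (sourcing): 4-iodobenzene-1,2-diol is taken as a catalogue compound.

Step 1
Reactants: 1 2,2-dimethyl-2H-chromene-6-carbonitrile
Product: 2 (3S,4S)-3,4-epoxy-2,2-dimethylchromane-6-carbonitrile
Conditions: (S,S)-N,N′-bis(3,5-di-tert-butylsalicylidene)-1,2-cyclohexanediaminomanganese chloride (2 mol %), aq. NaOCl (pH 11.3), 4-phenylpyridine N-oxide, CH2Cl2, 0 °C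
Reagents that add atoms: sodium hypochlorite, [Na+].[O-]Cl
Why: Jacobsen epoxidation of a cis-disubstituted, aryl-conjugated chromene is the model substrate class for salen–manganese oxo transfer, and the (S,S)-ligand should direct oxygen to the face that gives the (3S,4S)-epoxide, which fixes the later C3 carbinol configuration.

Step 2
Reactants: 2 (3S,4S)-3,4-epoxy-2,2-dimethylchromane-6-carbonitrile
Product: 3 (3S)-3-hydroxy-2,2-dimethylchromane-6-carbonitrile
Conditions: H2 (1 atm), 10% Pd/C, EtOAc, rt
Reagents that add atoms: none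
Why: Hydrogenolysis of a benzylic epoxide cleaves only the benzylic C4–O bond, so C3 is untouched and becomes the (S)-carbinol, while the aryl nitrile should survive neutral conditions at atmospheric pressure.

Step 3
Reactants: 3 (3S)-3-hydroxy-2,2-dimethylchromane-6-carbonitrile
Product: 4 (3S)-3-[(tert-butyldimethylsilyl)oxy]-2,2-dimethylchromane-6-carbonitrile
Conditions: TBSOTf, 2,6-lutidine, CH2Cl2, 0 °C
Reagents that add atoms: tert-butyldimethylsilyl trifluoromethanesulfonate, CC(C)(C)[Si](C)(C)OS(=O)(=O)C(F)(F)F
Why: The silyl triflate is reactive enough for the hindered secondary alcohol next to the gem-dimethyl carbon, and the ether then masks it through the hydride, bromination and base steps (silyl ether protection).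

Step 4
Reactants: 4 (3S)-3-[(tert-butyldimethylsilyl)oxy]-2,2-dimethylchromane-6-carbonitrile
Product: 6 (3S)-3-[(tert-butyldimethylsilyl)oxy]-2,2-dimethylchromane-6-carbaldehyde, via aluminium aldimine 5 (not isolated)
Conditions: iBu2AlH (1.2 equiv), CH2Cl2, −78 °C; then 1 M HCl, 0 °C
Reagents that add atoms: water, O
Why: Partial reduction of a nitrile with iBu2AlH stops at the N-aluminio aldimine at low temperature and brief cold hydrolysis releases the aldehyde without touching the hindered silyl ether.

Step 5
Reactants: 6 (3S)-3-[(tert-butyldimethylsilyl)oxy]-2,2-dimethylchromane-6-carbaldehyde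
Product: 7 {(3S)-3-[(tert-butyldimethylsilyl)oxy]-2,2-dimethylchroman-6-yl}methanol
Conditions: NaBH4, MeOH, 0 °C
Reagents that add atoms: none
Why: Borohydride reduction of an aryl aldehyde is chemoselective and creates no new stereocentre.

Step 6
Reactants: 7 {(3S)-3-[(tert-butyldimethylsilyl)oxy]-2,2-dimethylchroman-6-yl}methanol
Product: 8 (3S)-6-(bromomethyl)-3-[(tert-butyldimethylsilyl)oxy]-2,2-dimethylchromane
Conditions: CBr4, PPh3, CH2Cl2, 0 °C; used at once
Reagents that add atoms: tetrabromomethane, BrC(Br)(Br)Br
Why: The Appel reaction converts the primary benzylic alcohol to the bromide under neutral conditions that spare the silyl ether, and the electron-rich benzylic bromide is used without storage.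

Step 7
Reactants: 9 methoxyacetyl chloride
Product: 10 tert-butyl methoxyacetate
Conditions: tBuOH, pyridine, CH2Cl2, 0 °C → rt
Reagents that add atoms: tert-butanol, CC(C)(C)O
Why: Acylation of tert-butanol by the acid chloride gives the ester that will later be cleaved without touching a methyl ester (esterification).

Step 8
Reactants: 10 tert-butyl methoxyacetate
Product: 12 3-tert-butoxy-2-methoxy-3-oxopropanoic acid (racemic), via lithium enolate 11 (not isolated)
Conditions: LiN(iPr)2, THF, −78 °C; CO2 (g); then cold 1 M HCl
Reagents that add atoms: carbon dioxide, O=C=O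
Why: Carboxylation of the chelated α-alkoxy ester enolate with excess CO2 gives the malonic half-ester, whose stereocentre is irrelevant because it becomes sp2 in the next step.

Step 9
Reactants: 12 3-tert-butoxy-2-methoxy-3-oxopropanoic acid (racemic); 13 methyl (triphenylphosphoranylidene)acetate
Product: 16 1-tert-butyl 5-methyl 2-methoxypenta-2,3-dienedioate (racemic), via acid chloride 14 (not isolated), via acyl ketene 15 (not isolated)
Conditions: 1-chloro-N,N,2-trimethylprop-1-en-1-amine, CH2Cl2, 0 °C; then added to 13, Et3N, CH2Cl2, 0 °C → rt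
Reagents that add atoms: none
Why: The acid chloride forms under neutral conditions that keep the tert-butyl ester, Et3N dehydrohalogenates it to the alkoxycarbonyl ketene, and Wittig olefination of the ketene carbonyl by the stabilised ylide gives the allene-1,3-dicarboxylate; its racemic axis does not matter because step 10 passes through an achiral anion.

Step 10
Reactants: 16 1-tert-butyl 5-methyl 2-methoxypenta-2,3-dienedioate (racemic); 8 (3S)-6-(bromomethyl)-3-[(tert-butyldimethylsilyl)oxy]-2,2-dimethylchromane
Product: 17 1-tert-butyl 5-methyl (Sa)-2-methoxy-4-({(3S)-3-[(tert-butyldimethylsilyl)oxy]-2,2-dimethylchroman-6-yl}methyl)penta-2,3-dienedioate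
Conditions: the enantiomer of 4,4-dibutyl-2,6-bis(3,4,5-trifluorophenyl)-4,5-dihydro-3H-dinaphtho[2,1-c:1′,2′-e]azepinium bromide (2 mol %) that gives the drawn axial configuration, Cs2CO3, toluene, −20 °C
Reagents that add atoms: none
Why: Deprotonation of the acidic allenic C4–H gives a delocalised, achiral alkynyl-enolate that should be benzylated at the unsubstituted C4 terminus inside the chiral ammonium ion pair, so the catalyst sets the (Sa) axis and the now fully substituted allene can no longer racemise (asymmetric phase-transfer alkylation of a 1-substituted allene-1,3-dicarboxylate).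

Step 11
Reactants: 17 1-tert-butyl 5-methyl (Sa)-2-methoxy-4-({(3S)-3-[(tert-butyldimethylsilyl)oxy]-2,2-dimethylchroman-6-yl}methyl)penta-2,3-dienedioate
Product: 19 (Sa)-5-{(3S)-3-[(tert-butyldimethylsilyl)oxy]-2,2-dimethylchroman-6-yl}-2-methoxy-4-(methoxycarbonyl)penta-2,3-dienoic acid, via trimethylsilyl ester 18 (not isolated)
Conditions: TMSOTf, 2,6-lutidine, CH2Cl2, 0 °C; then pH 4 phosphate buffer
Reagents that add atoms: none
Why: Silylation of the ester carbonyl triggers loss of isobutene to the trimethylsilyl ester, which is hydrolysed on work-up, and these buffered aprotic conditions should spare the methoxyallene, the methyl ester and the silyl ether (silyl-triflate cleavage of a tert-butyl ester).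

Step 12
Reactants: 20 4-iodobenzene-1,2-diol
Product: 21 1,2-bis[(tert-butyldimethylsilyl)oxy]-4-iodobenzene
Conditions: TBSCl, imidazole, DMF, rt
Reagents that add atoms: tert-butyldimethylsilyl chloride, CC(C)(C)[Si](C)(C)Cl
Why: Imidazole-promoted silylation of both phenols masks the catechol against oxidation and palladium chelation and allows one fluoride deprotection at the end.

Step 13
Reactants: 19 (Sa)-5-{(3S)-3-[(tert-butyldimethylsilyl)oxy]-2,2-dimethylchroman-6-yl}-2-methoxy-4-(methoxycarbonyl)penta-2,3-dienoic acid; 21 1,2-bis[(tert-butyldimethylsilyl)oxy]-4-iodobenzene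
Product: 22 methyl (5S)-4-{3,4-bis[(tert-butyldimethylsilyl)oxy]phenyl}-5-({(3S)-3-[(tert-butyldimethylsilyl)oxy]-2,2-dimethylchroman-6-yl}methyl)-3-methoxy-2-oxo-2,5-dihydrofuran-5-carboxylate
Conditions: Pd(PPh3)4 (5 mol %), iPr2NEt (1.5 equiv), MeCN, 60 °C
Reagents that add atoms: none
Why: Oxidative addition of 21 to zerovalent palladium gives an arylpalladium iodide that engages the allene so that the aryl group ends on the central carbon and the carboxylate oxygen adds to the distal terminus (future C5) anti to palladium, after which reductive elimination releases the butenolide; whether Heck-type syn-carbopalladation of the acrylate-like distal double bond followed by anti displacement of palladium, or anti-oxypalladation followed by C–C reductive elimination, operates, the stereochemical result is the same. The closest known reaction type is the palladium-catalysed coupling–cyclisation of 2,3-allenoic acids with aryl halides to 4-aryl-2(5H)-furanones. The furanone ring closes in a 5-endo mode with respect to the distal allene double bond, forming the O1–C5 bond. The quaternary C5 is controlled by axial-to-central chirality transfer: the oxygen must attack the face of the allene terminus on its own side while palladium and the aryl group arrive from the methoxy side, so the (Sa) axis should map onto (5S). The step needs C–O closure to win over β-hydride elimination from the benzylic CH2 and over aryl–palladium addition across the enol-ether double bond; the cis-held carboxylate (used as its ammonium salt), the absence of any other accessible ring size and the Heck-type polarisation of the ester-bearing double bond are what should secure this.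

Step 14
Reactants: 22 methyl (5S)-4-{3,4-bis[(tert-butyldimethylsilyl)oxy]phenyl}-5-({(3S)-3-[(tert-butyldimethylsilyl)oxy]-2,2-dimethylchroman-6-yl}methyl)-3-methoxy-2-oxo-2,5-dihydrofuran-5-carboxylate
Product: 23 methyl (5S)-4-(3,4-dihydroxyphenyl)-5-{[(3S)-3-hydroxy-2,2-dimethylchroman-6-yl]methyl}-3-methoxy-2-oxo-2,5-dihydrofuran-5-carboxylate (CNP0289675.4)
Conditions: HF·pyridine (excess), THF, 0 °C → rt
Reagents that add atoms: none
Why: Acidic fluoride removes the two aryl silyl ethers and the hindered secondary silyl ether in one operation without opening the lactone, cleaving the methyl ester or enol ether, or oxidising the catechol (global desilylation).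

Compound list
1 | 2,2-dimethyl-2H-chromene-6-carbonitrile | CC1(C)C=Cc2cc(C#N)ccc2O1 | starting material
2 | (3S,4S)-3,4-epoxy-2,2-dimethylchromane-6-carbonitrile | CC1(C)Oc2ccc(C#N)cc2[C@@H]3O[C@H]13 | intermediate
3 | (3S)-3-hydroxy-2,2-dimethylchromane-6-carbonitrile | N#Cc1ccc2c(c1)C[C@H](O)C(C)(C)O2 | intermediate
4 | (3S)-3-[(tert-butyldimethylsilyl)oxy]-2,2-dimethylchromane-6-carbonitrile | N#Cc1ccc2c(c1)C[C@H](O[Si](C)(C)C(C)(C)C)C(C)(C)O2 | intermediate
5 | N-(diisobutylaluminio) aldimine of 6 | CC(C)C[Al](CC(C)C)N=Cc1ccc2c(c1)C[C@H](O[Si](C)(C)C(C)(C)C)C(C)(C)O2 | intermediate (not isolated)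
6 | (3S)-3-[(tert-butyldimethylsilyl)oxy]-2,2-dimethylchromane-6-carbaldehyde | O=Cc1ccc2c(c1)C[C@H](O[Si](C)(C)C(C)(C)C)C(C)(C)O2 | intermediate
7 | {(3S)-3-[(tert-butyldimethylsilyl)oxy]-2,2-dimethylchroman-6-yl}methanol | OCc1ccc2c(c1)C[C@H](O[Si](C)(C)C(C)(C)C)C(C)(C)O2 | intermediate
8 | (3S)-6-(bromomethyl)-3-[(tert-butyldimethylsilyl)oxy]-2,2-dimethylchromane | BrCc1ccc2c(c1)C[C@H](O[Si](C)(C)C(C)(C)C)C(C)(C)O2 | intermediate
9 | methoxyacetyl chloride | COCC(Cl)=O | starting material
10 | tert-butyl methoxyacetate | COCC(=O)OC(C)(C)C | intermediate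
11 | lithium enolate of tert-butyl methoxyacetate | [Li+].COC=C([O-])OC(C)(C)C | intermediate (not isolated)
12 | 3-tert-butoxy-2-methoxy-3-oxopropanoic acid (racemic) | COC(C(O)=O)C(=O)OC(C)(C)C | intermediate
13 | methyl (triphenylphosphoranylidene)acetate | COC(=O)C=P(c1ccccc1)(c1ccccc1)c1ccccc1 | starting material
14 | tert-butyl 3-chloro-2-methoxy-3-oxopropanoate | COC(C(Cl)=O)C(=O)OC(C)(C)C | intermediate (not isolated)
15 | tert-butyl 2-methoxy-3-oxoprop-2-enoate (acyl ketene) | COC(=C=O)C(=O)OC(C)(C)C | intermediate (not isolated)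
16 | 1-tert-butyl 5-methyl 2-methoxypenta-2,3-dienedioate (racemic) | COC(=O)C=C=C(OC)C(=O)OC(C)(C)C | intermediate
17 | 1-tert-butyl 5-methyl (Sa)-2-methoxy-4-({(3S)-3-[(tert-butyldimethylsilyl)oxy]-2,2-dimethylchroman-6-yl}methyl)penta-2,3-dienedioate | CC(C)(C)OC(=O)C(OC)=[C@@]=C(C(=O)OC)Cc1ccc2c(c1)C[C@H](O[Si](C)(C)C(C)(C)C)C(C)(C)O2 | intermediate
18 | trimethylsilyl ester of 19 | C[Si](C)(C)OC(=O)C(OC)=[C@@]=C(C(=O)OC)Cc1ccc2c(c1)C[C@H](O[Si](C)(C)C(C)(C)C)C(C)(C)O2 | intermediate (not isolated)
19 | (Sa)-5-{(3S)-3-[(tert-butyldimethylsilyl)oxy]-2,2-dimethylchroman-6-yl}-2-methoxy-4-(methoxycarbonyl)penta-2,3-dienoic acid | OC(=O)C(OC)=[C@@]=C(C(=O)OC)Cc1ccc2c(c1)C[C@H](O[Si](C)(C)C(C)(C)C)C(C)(C)O2 | intermediate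
20 | 4-iodobenzene-1,2-diol | Oc1ccc(I)cc1O | starting material
21 | 1,2-bis[(tert-butyldimethylsilyl)oxy]-4-iodobenzene | CC(C)(C)[Si](C)(C)Oc1ccc(I)cc1O[Si](C)(C)C(C)(C)C | intermediate
22 | methyl (5S)-4-{3,4-bis[(tert-butyldimethylsilyl)oxy]phenyl}-5-({(3S)-3-[(tert-butyldimethylsilyl)oxy]-2,2-dimethylchroman-6-yl}methyl)-3-methoxy-2-oxo-2,5-dihydrofuran-5-carboxylate | COC(=O)[C@@]1(Cc2ccc3c(c2)C[C@H](O[Si](C)(C)C(C)(C)C)C(C)(C)O3)OC(=O)C(OC)=C1c1ccc(O[Si](C)(C)C(C)(C)C)c(O[Si](C)(C)C(C)(C)C)c1 | intermediate
23 | methyl (5S)-4-(3,4-dihydroxyphenyl)-5-{[(3S)-3-hydroxy-2,2-dimethylchroman-6-yl]methyl}-3-methoxy-2-oxo-2,5-dihydrofuran-5-carboxylate | COC(=O)[C@@]1(Cc2ccc3c(c2)C[C@H](O)C(C)(C)O3)OC(=O)C(OC)=C1c1ccc(O)c(O)c1 | target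

Total step count: 14. Longest linear sequence: 10 (steps 1–6, 10, 11, 13, 14).

Steps most likely to fail

Step 13. The alkyl/allyl-palladium intermediate may undergo β-hydride elimination from the benzylic methylene and give an open-chain diene, or the aryl–palladium may add across the enol-ether double bond so that axial-to-central fidelity is lost. The fallback closes the ring before the quaternary centre is made. It sets out from 16: the tert-butyl ester is cleaved as in step 11 to 2,5-dimethoxy-5-oxopenta-2,3-dienoic acid F1. Coupling–cyclisation of this acid with 21 under the step 13 conditions has no β-hydrogen to lose and no stereochemical demand, and should give racemic methyl 4-{3,4-bis[(tert-butyldimethylsilyl)oxy]phenyl}-3-methoxy-2-oxo-2,5-dihydrofuran-5-carboxylate F2. Its acidic C5–H is then removed to an aromatic 2-oxidofuran, which is benzylated at C5 with 8 under the chiral phase-transfer conditions of step 10, here with the (11bS)-configured ammonium catalyst. Because 8 is enantiopure, the C5 epimers are diastereomers and can be separated by chromatography. The sequence comes back to the route at 22.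

Step 10. Alkylation may occur at the methoxy-bearing carbon (giving the alkyne isomer) instead of the unsubstituted terminus, or facial discrimination in the ion pair may be poor with a methoxy in place of an alkyl substituent. The fallback builds the benzyl group into the ylide and sets out from 13 and 8. Alkylation of 13 with 8 should give {3-[(3S)-3-[(tert-butyldimethylsilyl)oxy]-2,2-dimethylchroman-6-yl]-1-methoxy-1-oxopropan-2-yl}triphenylphosphonium bromide F3, which aqueous NaOH converts to methyl 3-{(3S)-3-[(tert-butyldimethylsilyl)oxy]-2,2-dimethylchroman-6-yl}-2-(triphenylphosphoranylidene)propanoate F4. Wittig reaction of this ylide with ketene 15 (generated from 12 as in step 9) should give 17 together with its axial epimer, 1-tert-butyl 5-methyl (Ra)-2-methoxy-4-({(3S)-3-[(tert-butyldimethylsilyl)oxy]-2,2-dimethylchroman-6-yl}methyl)penta-2,3-dienedioate F5. The two are diastereomers and are separated by preparative HPLC on a chiral stationary phase. The sequence comes back to the route at 17.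

Step 9. The acid chloride may acylate the ylide at carbon faster than it is dehydrohalogenated, or the acyl ketene may dimerise. The fallback makes the allene by elimination instead of olefination and sets out from 12. Activation with 1,1′-carbonyldiimidazole should give tert-butyl 3-(1H-imidazol-1-yl)-2-methoxy-3-oxopropanoate F6. Decarboxylative Claisen condensation with potassium methyl malonate, MgCl2 and Et3N then gives 1-tert-butyl 5-methyl 2-methoxy-3-oxopentanedioate F7. Triflation (Tf2O, iPr2NEt, −78 °C) gives 1-tert-butyl 5-methyl 2-methoxy-3-{[(trifluoromethyl)sulfonyl]oxy}pent-3-enedioate F8, and Et3N-induced 1,2-elimination of the β-triflate (the classical β-leaving-group glutaconate route to allene-1,3-dicarboxylates) comes back to the route at 16.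

Further compounds
F1 | step 13 | 2,5-dimethoxy-5-oxopenta-2,3-dienoic acid (racemic) | COC(=O)C=C=C(OC)C(O)=O
F2 | step 13 | methyl 4-{3,4-bis[(tert-butyldimethylsilyl)oxy]phenyl}-3-methoxy-2-oxo-2,5-dihydrofuran-5-carboxylate (racemic) | COC(=O)C1OC(=O)C(OC)=C1c1ccc(O[Si](C)(C)C(C)(C)C)c(O[Si](C)(C)C(C)(C)C)c1
F3 | step 10 | {3-[(3S)-3-[(tert-butyldimethylsilyl)oxy]-2,2-dimethylchroman-6-yl]-1-methoxy-1-oxopropan-2-yl}triphenylphosphonium bromide | COC(=O)C(Cc1ccc2c(c1)C[C@H](O[Si](C)(C)C(C)(C)C)C(C)(C)O2)[P+](c1ccccc1)(c1ccccc1)c1ccccc1.[Br-]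
F4 | step 10 | methyl 3-{(3S)-3-[(tert-butyldimethylsilyl)oxy]-2,2-dimethylchroman-6-yl}-2-(triphenylphosphoranylidene)propanoate | COC(=O)C(Cc1ccc2c(c1)C[C@H](O[Si](C)(C)C(C)(C)C)C(C)(C)O2)=P(c1ccccc1)(c1ccccc1)c1ccccc1
F5 | step 10 | 1-tert-butyl 5-methyl (Ra)-2-methoxy-4-({(3S)-3-[(tert-butyldimethylsilyl)oxy]-2,2-dimethylchroman-6-yl}methyl)penta-2,3-dienedioate | CC(C)(C)OC(=O)C(OC)=[C@]=C(C(=O)OC)Cc1ccc2c(c1)C[C@H](O[Si](C)(C)C(C)(C)C)C(C)(C)O2
F6 | step 9 | tert-butyl 3-(1H-imidazol-1-yl)-2-methoxy-3-oxopropanoate | COC(C(=O)n1ccnc1)C(=O)OC(C)(C)C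
F7 | step 9 | 1-tert-butyl 5-methyl 2-methoxy-3-oxopentanedioate | COC(=O)CC(=O)C(OC)C(=O)OC(C)(C)C
F8 | step 9 | 1-tert-butyl 5-methyl 2-methoxy-3-{[(trifluoromethyl)sulfonyl]oxy}pent-3-enedioate | COC(=O)C=C(OS(=O)(=O)C(F)(F)F)C(OC)C(=O)OC(C)(C)C
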